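**Strategy.** Numbering follows ent-kaurane. The C19 carboxyl and C6 formyl groups on the adjacent ring A carbons C4 and C5 are treated as an opened 5-alkoxybutenolide. Rings C and D (bicyclo[3.2.1]octane C8, C9, C11 to C16) are made first from a chiral cyclohexene hemiester. Ring A (C1 to C5, C10) is closed last at C5–C10: hydrogen-atom transfer to a 1,1-disubstituted alkene on C9 gives the tertiary C10 radical, which adds 6-endo to a tethered (5S)-menthyloxybutenolide and sets quaternary C10 and C5 in one operation. The precursor is the bicycle joined through a three-carbon chain to the butenolide; C4 methylation, oxidation and hydrolysis complete the target.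

Key step: step 11

Atom labels used below: ring A = C1–C5, C10 (C18 methyl and C19 carboxyl on C4, C6 formyl on C5, C20 methyl on C10); ring C = C8, C9, C11–C14 (C7 formyl on C8); ring D = C8, C13–C16 (C17 hydroxymethyl on C16).

Assumption: the target is drawn as the open 6-formyl-19-carboxylic acid; ring–chain tautomerism to its 6-hydroxy-6,19-lactone is possible and is taken as the same compound.

Step 1
Reactants: 1 (1R,6S)-6-(methoxycarbonyl)cyclohex-3-ene-1-carboxylic acid (cis hemiester); 2 2,3-dibromoprop-1-ene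
Product: 3 (1R,6R)-6-(2-bromoprop-2-en-1-yl)-6-(methoxycarbonyl)cyclohex-3-ene-1-carboxylic acid (bromoallyl group trans to the carboxyl, ester cis to it)
Conditions: LiN(iPr)2 (2.2 equiv), THF, −78 to −20 °C; then 2, −78 °C to rt; aq. HCl
Reagents that add atoms: none
Why: Alkylation of the carboxylate/ester-enolate dianion: the allylic bromide should attack the enolate face opposite the pseudo-axial neighbouring carboxylate, which creates quaternary C8 with the 2-bromoallyl group (C15–C17) trans to the C10 carboxyl, so that the two carbonyl groups stay cis.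

Step 2
Reactants: 3 (1R,6R)-6-(2-bromoprop-2-en-1-yl)-6-(methoxycarbonyl)cyclohex-3-ene-1-carboxylic acid
Product: 5 methyl (1R,6R)-6-acetyl-1-(2-bromoprop-2-en-1-yl)cyclohex-3-ene-1-carboxylate, via acid chloride 4 (not isolated)
Conditions: (COCl)2, DMF (cat.), CH2Cl2, 0 °C to rt; then Me2CuLi, Et2O, −78 °C
Reagents that add atoms: lithium dimethylcuprate, [Li+].C[Cu-]C
Why: Acyl substitution of the acid chloride by Me2CuLi should stop at the methyl ketone (C10 with the future C20), and neither the hindered ester, the vinyl bromide nor the C9 stereocentre is touched at −78 °C.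

Step 3
Reactants: 5 methyl (1R,6R)-6-acetyl-1-(2-bromoprop-2-en-1-yl)cyclohex-3-ene-1-carboxylate
Product: 6 methyl (1R,2R,5R)-2-acetyl-6-methylidenebicyclo[3.2.1]octane-1-carboxylate
Conditions: Bu3SnH (1.5 equiv), AIBN (10 mol%), PhH (0.2 M), 80 °C
Reagents that add atoms: none
Why: Tin-hydride vinyl-radical cyclisation, 5-exo-trig onto C13 of the ring alkene, should close ring D as the bicyclo[3.2.1]octane with its exocyclic methylene; the bridge can only form cis, which fixes C13, and the high Bu3SnH concentration reduces the C12 radical before any homoallyl rearrangement.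

Step 4
Reactants: 6 methyl (1R,2R,5R)-2-acetyl-6-methylidenebicyclo[3.2.1]octane-1-carboxylate
Product: 7 methyl (1R,2R,5R,6R)-2-acetyl-6-hydroxy-6-(hydroxymethyl)bicyclo[3.2.1]octane-1-carboxylate (tertiary hydroxyl exo)
Conditions: OsO4 (2 mol%), NMO, acetone/H2O (4:1), rt
Reagents that add atoms: N-methylmorpholine N-oxide, C[N+]1([O-])CCOCC1; water, O
Why: Catalytic dihydroxylation (Upjohn conditions) of the only alkene from its exo face, the face syn to the one-carbon bridge C14 and away from the axial hydrogen on C11, should place the C16 hydroxyl exo and C17 endo as in the target.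

Step 5
Reactants: 7 methyl (1R,2R,5R,6R)-2-acetyl-6-hydroxy-6-(hydroxymethyl)bicyclo[3.2.1]octane-1-carboxylate
Product: 8 acetonide of 7 (2,2-dimethyl-1,3-dioxolane spiro at C16, with C17 in the dioxolane ring)
Conditions: Me2C(OMe)2, PPTS (cat.), CH2Cl2, rt
Reagents that add atoms: 2,2-dimethoxypropane, COC(C)(C)OC
Why: Acid-catalysed transketalisation ties the 1,2-diol up as its acetonide, so that it survives the strong bases, the hydride and the radical step that follow.

Step 6
Reactants: 8 acetonide of 7
Product: 9 enol triflate of 8 (C10 bears OSO2CF3 and the methylene C20; C9 unchanged)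
Conditions: KN(SiMe3)2 added last to 8 and N-(5-chloro-2-pyridyl)triflimide, THF, −78 °C
Reagents that add atoms: N-(5-chloropyridin-2-yl)-1,1,1-trifluoro-N-(trifluoromethylsulfonyl)methanesulfonamide, O=S(=O)(N(c1ccc(Cl)cn1)S(=O)(=O)C(F)(F)F)C(F)(F)F
Why: Kinetic deprotonation of the methyl ketone at its methyl group (C9–H is tertiary and hindered) and O-sulfonylation should give the 1,1-disubstituted enol triflate; adding the base to the ketone and triflating agent keeps the enolate from attacking the neighbouring ester.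

Step 7
Reactants: 9 enol triflate of 8
Product: 10 primary alcohol from 9 (hydroxymethyl C7 on C8; enol triflate and acetonide retained)
Conditions: iBu2AlH (2.5 equiv), CH2Cl2, −78 °C
Reagents that add atoms: none
Why: iBu2AlH should reduce the neopentyl methyl ester to the primary alcohol at low temperature, conditions under which enol triflates and acetonides are inert.

Step 8
Reactants: 11 (5S)-5-{[(1S,2R,5S)-5-methyl-2-(propan-2-yl)cyclohexyl]oxy}furan-2(5H)-one
Product: 13 (5S)-3-bromo-5-{[(1S,2R,5S)-5-methyl-2-(propan-2-yl)cyclohexyl]oxy}furan-2(5H)-one, via dibromide 12 (not isolated)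
Conditions: Br2, CH2Cl2, 0 °C to rt; then Et3N, 0 °C
Reagents that add atoms: bromine, BrBr
Why: Anti addition of bromine to the butenolide alkene followed by base-induced loss of HBr (the acidic α-hydrogen is removed) should give the α-bromobutenolide without touching the acetal stereocentre.

Step 9
Reactants: 13 (5S)-3-bromo-5-(menthyloxy)furan-2(5H)-one; 14 allyltributylstannane
Product: 15 (5S)-3-(prop-2-en-1-yl)-5-{[(1S,2R,5S)-5-methyl-2-(propan-2-yl)cyclohexyl]oxy}furan-2(5H)-one
Conditions: Pd(PPh3)4 (5 mol%), PhMe, 90 °C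
Reagents that add atoms: none
Why: Stille cross-coupling of the alkenyl bromide with the allylstannane proceeds under neutral conditions, so the base-sensitive acetal centre should keep its configuration.

Step 10
Reactants: 15 (5S)-3-allyl-5-(menthyloxy)furan-2(5H)-one; 10 primary alcohol bearing the enol triflate
Product: 17 cyclisation precursor (on C9 the alkene C10(=C20H2), whose chain C1–C2–C3 ends at the α-carbon C4 of the (5S)-menthyloxybutenolide; C7 alcohol and acetonide as in 10), via alkylborane 16 (not isolated)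
Conditions: 9-BBN-H, THF, rt; then 10, Pd(dppf)Cl2 (5 mol%), AsPh3, K3PO4 (aq), DMF, rt
Reagents that add atoms: none
Why: 9-BBN-H should hydroborate only the terminal alkene with boron at the terminal carbon C1, and the primary alkylborane then undergoes B-alkyl Suzuki–Miyaura coupling with the enol triflate under Pd(dppf)Cl2 catalysis to form the C1–C10 bond.

Step 11
Reactants: 17 cyclisation precursor
Product: 18 ring A-closed lactone alcohol (cyclohexane C1–C5/C10 cis-fused at C4–C5 to the γ-lactone C19(=O)–O–C6; menthyloxy on C6 trans to C10; C20 methyl on C10 trans to H5; H4 cis to H5)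
Conditions: Fe(acac)3 (30 mol%), PhSiH3 (2.5 equiv), EtOH/(CH2OH)2 (5:1), 60 °C, 0.01 M, Ar
Reagents that add atoms: none
Why: Hydrogen-atom transfer from the iron hydride formed from Fe(acac)3 and PhSiH3 to the CH2 terminus of the 1,1-disubstituted alkene makes the C20 methyl group and the tertiary C10 radical, which adds to the β-carbon C5 of the tethered butenolide; the α-carbonyl radical at C4 is then reduced by divalent iron to the enolate and protonated by ethanol. The closest known reactions are the iron-hydride reductive olefin coupling (intramolecular Giese cyclisation) and the additions of tertiary radicals to 5-alkoxybutenolides trans to the alkoxy group. Ring A is closed in the 6-endo-trig mode through the C5–C10 bond, because the nucleophilic radical attacks the β-carbon of the α-tethered acceptor and not the α-carbon (5-exo). C5 is controlled by the (S)-configured acetal carbon C6, whose menthyloxy group shields one face of the butenolide, and C10 by the chair-like transition state in which C6 stays anti to C3 (equatorial) and the bulky bicyclic group on C10 is equatorial, so that the new methyl group is axial and trans to H5. The step needs hydrogen-atom transfer to occur only at the electron-rich alkene and cyclisation to outrun reduction of the radical; the absence of any other unactivated alkene (the ring D methylene is already the protected diol), the electron-poor nature of the butenolide alkene and high dilution should secure this.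

Step 12
Reactants: 18 ring A-closed lactone alcohol
Product: 19 C4-methylated lactone alcohol (C18 methyl on C4 cis to H5 and trans to C10; lactone carbonyl C19 syn to C20)
Conditions: LiN(iPr)2 (2.3 equiv), THF, −78 °C; MeI, DMPU, −78 to −40 °C
Reagents that add atoms: iodomethane, CI
Why: The lithium enolate of the lactone should be methylated on the face opposite the C5 substituent (C10), the usual course for 4-substituted butanolide enolates and the only one that keeps the lactone cis-fused to ring A, which makes C18 equatorial and C19 axial; the lithium alkoxide of the C7 alcohol does not react with MeI at −78 °C.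

Step 13
Reactants: 19 C4-methylated lactone alcohol
Product: 20 C7 aldehyde (formyl group on C8; acetonide and menthyl pseudoester retained)
Conditions: DMP, CH2Cl2, rt
Reagents that add atoms: none
Why: Dess–Martin oxidation should convert the hindered primary alcohol into the non-enolisable C7 aldehyde under near-neutral conditions that leave both acetals intact.

Step 14
Reactants: 20 C7 aldehyde
Product: 21 target, 16,17-dihydroxy-6,7-seco-ent-kaurane-6,7-dial-19-oic acid
Conditions: 2 M HCl, THF/H2O, 45 °C
Reagents that add atoms: water, O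
Why: Aqueous acid should hydrolyse the acetonide to the 16,17-diol and the menthyl pseudoester (through the cyclic acyloxocarbenium ion) to the 6-hydroxy-6,19-lactone, the ring tautomer of the C6 aldehyde and C19 acid, without affecting any stereocentre.

**Compound list**

1 | (1R,6S)-6-(methoxycarbonyl)cyclohex-3-ene-1-carboxylic acid (cis hemiester) | OC(=O)[C@@H]1CC=CC[C@@H]1C(=O)OC | starting material
2 | 2,3-dibromoprop-1-ene | C=C(Br)CBr | starting material
3 | (1R,6R)-6-(2-bromoprop-2-en-1-yl)-6-(methoxycarbonyl)cyclohex-3-ene-1-carboxylic acid | OC(=O)[C@@H]1CC=CC[C@@]1(C(=O)OC)CC(Br)=C | intermediate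
4 | methyl (1R,6R)-1-(2-bromoprop-2-en-1-yl)-6-(chlorocarbonyl)cyclohex-3-ene-1-carboxylate | ClC(=O)[C@@H]1CC=CC[C@@]1(C(=O)OC)CC(Br)=C | intermediate
5 | methyl (1R,6R)-6-acetyl-1-(2-bromoprop-2-en-1-yl)cyclohex-3-ene-1-carboxylate | CC(=O)[C@@H]1CC=CC[C@@]1(C(=O)OC)CC(Br)=C | intermediate
6 | methyl (1R,2R,5R)-2-acetyl-6-methylidenebicyclo[3.2.1]octane-1-carboxylate | CC(=O)[C@@H]1CC[C@@H]2C[C@@]1(C(=O)OC)CC2=C | intermediate
7 | methyl (1R,2R,5R,6R)-2-acetyl-6-hydroxy-6-(hydroxymethyl)bicyclo[3.2.1]octane-1-carboxylate | CC(=O)[C@@H]1CC[C@@H]2C[C@@]1(C(=O)OC)C[C@]2(O)CO | intermediate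
8 | acetonide of 7 | CC(=O)[C@@H]1CC[C@@H]2C[C@@]1(C(=O)OC)C[C@]2(OC(C)(C)O3)C3 | intermediate
9 | enol triflate of 8 | C=C(OS(=O)(=O)C(F)(F)F)[C@@H]1CC[C@@H]2C[C@@]1(C(=O)OC)C[C@]2(OC(C)(C)O3)C3 | intermediate
10 | primary alcohol from 9 | C=C(OS(=O)(=O)C(F)(F)F)[C@@H]1CC[C@@H]2C[C@@]1(CO)C[C@]2(OC(C)(C)O3)C3 | intermediate
11 | (5S)-5-{[(1S,2R,5S)-5-methyl-2-(propan-2-yl)cyclohexyl]oxy}furan-2(5H)-one | O=C1C=C[C@@H](O[C@H]2C[C@@H](C)CC[C@@H]2C(C)C)O1 | starting material
12 | 3,4-dibromide of 11 (Br on C4 trans to the menthyloxy group, Br on C3 trans to Br on C4) | O=C1[C@@H](Br)[C@H](Br)[C@@H](O[C@H]2C[C@@H](C)CC[C@@H]2C(C)C)O1 | intermediate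
13 | (5S)-3-bromo-5-(menthyloxy)furan-2(5H)-one | O=C1C(Br)=C[C@@H](O[C@H]2C[C@@H](C)CC[C@@H]2C(C)C)O1 | intermediate
14 | allyltributylstannane | C=CC[Sn](CCCC)(CCCC)CCCC | starting material
15 | (5S)-3-allyl-5-(menthyloxy)furan-2(5H)-one | O=C1C(CC=C)=C[C@@H](O[C@H]2C[C@@H](C)CC[C@@H]2C(C)C)O1 | intermediate
16 | B-alkyl-9-borabicyclo[3.3.1]nonane from 15 | O=C1C(CCCB2C3CCCC2CCC3)=C[C@@H](O[C@H]4C[C@@H](C)CC[C@@H]4C(C)C)O1 | intermediate
17 | cyclisation precursor | C=C(CCCC4=C[C@@H](O[C@H]5C[C@@H](C)CC[C@@H]5C(C)C)OC4=O)[C@@H]1CC[C@@H]2C[C@@]1(CO)C[C@]2(OC(C)(C)O3)C3 | intermediate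
18 | ring A-closed lactone alcohol | C[C@@]1([C@@H]2CC[C@@H]3C[C@@]2(CO)C[C@]3(OC(C)(C)O6)C6)CCC[C@H]4C(=O)O[C@H](O[C@H]5C[C@@H](C)CC[C@@H]5C(C)C)[C@@H]14 | intermediate
19 | C4-methylated lactone alcohol | C[C@@]1([C@@H]2CC[C@@H]3C[C@@]2(CO)C[C@]3(OC(C)(C)O6)C6)CCC[C@@]4(C)C(=O)O[C@H](O[C@H]5C[C@@H](C)CC[C@@H]5C(C)C)[C@@H]14 | intermediate
20 | C7 aldehyde | C[C@@]1([C@@H]2CC[C@@H]3C[C@@]2(C=O)C[C@]3(OC(C)(C)O6)C6)CCC[C@@]4(C)C(=O)O[C@H](O[C@H]5C[C@@H](C)CC[C@@H]5C(C)C)[C@@H]14 | intermediate
21 | 16,17-dihydroxy-6,7-seco-ent-kaurane-6,7-dial-19-oic acid | C[C@@]1([C@@H]2CC[C@@H]3C[C@@]2(C=O)C[C@]3(O)CO)CCC[C@@](C)(C(=O)O)[C@H]1C=O | target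

**Step count.** Total: 14 steps. Longest linear sequence: 12 steps (steps 1–7 and 10–14); steps 8 and 9 form the side branch.

**Steps most likely to fail**

Step 11. The tertiary C10 radical may be reduced to the alkane, the alkene may migrate by reversible hydrogen-atom transfer, or the radical may be relayed to the C7 carbinol carbon by a 1,5-hydrogen shift before the hindered C5–C10 bond forms. The fallback generates the same radical without a metal hydride present in the cyclisation. Setting out from 17, silylation (tBuMe2SiCl, imidazole) would give the tert-butyldimethylsilyl ether F1. Mukaiyama hydration (Co(acac)2, PhSiH3, O2) would give the tertiary C10 alcohol F2. Acylation with methyl chlorooxoacetate (Et3N, DMAP) would give the methyl oxalate F3, and CsOH (1 equiv) the caesium oxalate F4. Blue-light irradiation with Ir[dF(CF3)ppy]2(dtbbpy)PF6 (DME/DMF, H2O) would expel two molecules of CO2 and close ring A to the silyl ether F5. Bu4NF would then return to 18.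

Step 10. The aqueous base may deprotonate the acetal carbon C6 (epimerisation through the 2-alkoxyfuranolate) or open the pseudoester, while transmetalation to the hindered triflate is slow. The fallback is a base-free Negishi union. Setting out from 10, Et3SiCl/imidazole would give the triethylsilyl ether F6. From 15, hydroboration as in step 10 and cleavage of borane 16 with ICl/NaOAc in MeOH would give the primary iodide F7, and zinc insertion (Zn, LiCl, THF) the alkylzinc iodide F8. Pd(dppf)Cl2-catalysed coupling of F8 with F6 in THF would give the coupled silyl ether F9, and Bu4NF buffered with AcOH would return to 17.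

Step 14. The acid strength needed to cleave the menthyl acetal may ionise the tertiary C16 carbinol (dehydration or a pinacol-type hydride shift) before the pseudoester is hydrolysed. The fallback separates the two unmaskings and opens the pseudoester by acyl attack instead. Setting out from 20, AcOH/H2O (4:1, 40 °C) would remove only the acetonide and give the diol F10. LiOH (THF/H2O, 0 °C) would then attack the C19 carbonyl, releasing the C6 aldehyde, the C19 carboxylate and menthol, and acidification to pH 3 would give 21.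

**Further compounds**

F1 | step 11 | tert-butyldimethylsilyl ether of 17 | C=C(CCCC4=C[C@@H](O[C@H]5C[C@@H](C)CC[C@@H]5C(C)C)OC4=O)[C@@H]1CC[C@@H]2C[C@@]1(CO[Si](C)(C)C(C)(C)C)C[C@]2(OC(C)(C)O3)C3
F2 | step 11 | tertiary C10 alcohol from F1 (either epimer at C10) | CC(O)(CCCC4=C[C@@H](O[C@H]5C[C@@H](C)CC[C@@H]5C(C)C)OC4=O)[C@@H]1CC[C@@H]2C[C@@]1(CO[Si](C)(C)C(C)(C)C)C[C@]2(OC(C)(C)O3)C3
F3 | step 11 | methyl oxalate of F2 | CC(OC(=O)C(=O)OC)(CCCC4=C[C@@H](O[C@H]5C[C@@H](C)CC[C@@H]5C(C)C)OC4=O)[C@@H]1CC[C@@H]2C[C@@]1(CO[Si](C)(C)C(C)(C)C)C[C@]2(OC(C)(C)O3)C3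
F4 | step 11 | caesium oxalate of F2 | [Cs+].CC(OC(=O)C([O-])=O)(CCCC4=C[C@@H](O[C@H]5C[C@@H](C)CC[C@@H]5C(C)C)OC4=O)[C@@H]1CC[C@@H]2C[C@@]1(CO[Si](C)(C)C(C)(C)C)C[C@]2(OC(C)(C)O3)C3
F5 | step 11 | tert-butyldimethylsilyl ether of 18 | C[C@@]1([C@@H]2CC[C@@H]3C[C@@]2(CO[Si](C)(C)C(C)(C)C)C[C@]3(OC(C)(C)O6)C6)CCC[C@H]4C(=O)O[C@H](O[C@H]5C[C@@H](C)CC[C@@H]5C(C)C)[C@@H]14
F6 | step 10 | triethylsilyl ether of 10 | C=C(OS(=O)(=O)C(F)(F)F)[C@@H]1CC[C@@H]2C[C@@]1(CO[Si](CC)(CC)CC)C[C@]2(OC(C)(C)O3)C3
F7 | step 10 | (5S)-3-(3-iodopropyl)-5-(menthyloxy)furan-2(5H)-one | O=C1C(CCCI)=C[C@@H](O[C@H]2C[C@@H](C)CC[C@@H]2C(C)C)O1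
F8 | step 10 | alkylzinc iodide from F7 | O=C1C(CCC[Zn]I)=C[C@@H](O[C@H]2C[C@@H](C)CC[C@@H]2C(C)C)O1
F9 | step 10 | triethylsilyl ether of 17 | C=C(CCCC4=C[C@@H](O[C@H]5C[C@@H](C)CC[C@@H]5C(C)C)OC4=O)[C@@H]1CC[C@@H]2C[C@@]1(CO[Si](CC)(CC)CC)C[C@]2(OC(C)(C)O3)C3
F10 | step 14 | 16,17-diol from 20 (menthyl pseudoester retained) | C[C@@]1([C@@H]2CC[C@@H]3C[C@@]2(C=O)C[C@]3(O)CO)CCC[C@@]4(C)C(=O)O[C@H](O[C@H]5C[C@@H](C)CC[C@@H]5C(C)C)[C@@H]14
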